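**One constant fails.** One first-order constant cannot carry the last substrate readings of both earlier runs: they give 0.00918 /min in delta and 0.00792 /min in alpha, so as read, delta, with the smaller charge, stands faster per mole than alpha.

the same everywhere: gas 1.3 mM (held)

| run | substrate | free catalyst | temperature | remark | time |
|---|---|---|---|---|---|
| delta | 30 mM | 40 µM | 35 °C | run made earlier |  |
| alpha | 40 mM | 40 µM | 35 °C | run made earlier |  |
| ochre | 20 mM | 25 µM | 5 °C |  | 1.5 h |
| red | 20 mM | 40 µM | 55 °C |  | 1.5 h |
| grey | 20 mM | 40 µM | 35 °C |  | 1.5 h |
| green | 20 mM | 20 µM | 35 °C |  | 1.5 h |

| run | time / min | product / % | substrate / % |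
|---|---|---|---|
| delta | 4.00 | 4.0 | 96.3 |
| delta | 10.0 | 7.4 | 94.9 |
| delta | 25.0 | 18.4 | 79.6 |
| delta | 50.0 | 38.2 | 63.2 |
| alpha | 15.0 | 8.4 | 89.8 |
| alpha | 25.0 | 17.8 | 83.6 |
| alpha | 40.0 | 29.2 | 71.4 |
| alpha | 50.0 | 33.1 | 67.3 |

(each reading ± 1 percentage point)

- for product the crystals are counted in
- as a solid, counted per litre of solution: crystals
- at the start none of partner is dissolved
- reactions considered so far: partner + free catalyst <-> catalyst intermediate A; substrate + catalyst intermediate A <-> catalyst intermediate B; catalyst intermediate B -> free catalyst + product; gas <-> partner; crystals <-> product; partner -> decomposed reagent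
- the earlier runs do not show what temperature does; that part of a forecast is a guess
- no earlier run changes the charge of free catalyst; that part of a forecast is a guess

- all flasks from highest to lowest amount of product, in percent of the substrate charged, at 1.5 h (ochre / red / grey / green)
- the amount of product, in percent of the substrate charged of the flask you put first, at 1.5 h
- the amount of product, in percent of the substrate charged of the flask you put last, at 1.5 h

**The ledger.** I keep the books on substrate, the limiting reagent. The first entry is substrate bound as catalyst intermediate B, which cannot exceed the catalyst charged, 0.200% of the substrate in grey. The second is product, crystals counted in. The third is substrate left. The last delta readings of these two add up to 101%, so the books close within the scatter.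

**The rate.** For c(substrate) I take the saturating rate V·c/(K + c), which integrates to K·ln(charge/c) + (charge − c) = V·t. The last readings of delta and alpha give K = 32.5 mM and V = 0.519 mM/min. This K is the half-saturation concentration, an apparent Michaelis constant: the c(substrate) at which the rate stands at half of V. It comes from a small difference between two runs, so it is a loose reading.

**Grey's books.** Solving the integrated form by substitution, I get 64.7% product in grey. The earlier runs show nothing of temperature, so my books stop at 35 °C.

**The forecast.** The forecast orders the flasks red > grey > green > ochre, with 85% first and 5% last, and says “Temperature is a guess”.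

**The flasks.** The order is red > grey > green > ochre, with red at 81.2% and ochre at 10.1%.

    partner + free catalyst ⇌ catalyst intermediate A (K = 426 /M, k = 30700 /M/min, Ea = 37.0 kJ/mol, ΔH = −18.0 kJ/mol)
    substrate + catalyst intermediate A ⇌ catalyst intermediate B (K = 710 /M, k = 1260 /M/min, Ea = 39.0 kJ/mol, ΔH = −41.0 kJ/mol)
    catalyst intermediate B → free catalyst + product (k = 54.3 /min, Ea = 81.0 kJ/mol)
    gas ⇌ partner, rate k4*(csat - [partner]) (kL = 0.699 /min)
    crystals ⇌ product, rate k5*(cs5 - [product]) while solid is left; crystals form when [product] > cs5 (solubility = 6.70 mM, k = 1.75 /min)
    partner → decomposed reagent (k = 0.0435 /min, Ea = 81.0 kJ/mol)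
    (constants at 35 °C)

**Read backwards.** With K = 32.5 mM, the integrated form reckons 92.6 min for the 65.8% of grey, against the 90 min that grey has. For green, if V is scaled to its catalyst, it reckons 99.2 min for its 41.5%. In grey, substrate turns over while free catalyst, the resting state, holds 67.5% of the catalyst at 1.50 h, more than either intermediate. Crystals in grey rise from 4.89% at 0.750 h to 32.1% at 1.50 h, with 34.2% of the substrate left.

Readings and results are simulated from invented constants, and the scatter is random.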